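**Plan**

- Cuts: ring B at its C=C bond (ring-closing metathesis) and at the lactone O–CH2 bond (carboxylate alkylation); the ester O–CH2 bond on the quaternary carbinol (epoxide opening by the ring C acid); the exocyclic C–C bond of that carbinol (sulfonium ylide on a ring A ketone); ring A across two C–C bonds ([4+2]).
- Enabling feature: in ring A (the cyclohexane) the isopropyl carbon, the fusion carbon carrying the ring B alkene and the fusion carbon carrying the lactone carbonyl are neighbours and trans,trans, and the next ring carbon is the oxygenated quaternary one. That is the pattern a 1-oxygenated 4-isopropyl diene and an E aldehyde ester give by endo cycloaddition.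
- Forward order: ring A first, then ketone and spiro-epoxide; the ring C acid is made separately from the same aldehyde; the two are joined by epoxide opening; ring B is closed last; one acidolysis ends the route.
- Stereochemistry: the ring A triad from the catalyst-controlled endo cycloaddition; the tertiary carbinol from axial ylide attack; the ring C isopropyl centre from enamine catalysis and its neighbour from anti conjugate addition; the ring B alkene geometry from the ring, the side-chain alkene from the phosphonate olefination.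

Key step: step 3

Remark on the chemistry: ring A is the cyclohexane, ring B the seven-membered lactone, ring C the cyclohexene of the side chain; both antipodes of the two amine catalysts are taken as purchasable, and enol-acetate isomers other than 1E,3E are assumed to be inert in the cycloaddition.

**Route**

Step 1
Reactants: 1 3-methylbutanal (isovaleraldehyde)
Product: 2 (2E)-5-methylhex-2-enal
Conditions: Ph3P=CHCHO, toluene, 80 °C
Reagents that add atoms: (triphenylphosphoranylidene)acetaldehyde, O=CC=P(c1ccccc1)(c1ccccc1)c1ccccc1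
Why: Wittig olefination with the formyl-stabilised ylide is reversible in its addition step and should give the E enal, and the conjugated product is less electrophilic than 1 and is homologated further only slowly.

Step 2
Reactants: 2 (2E)-5-methylhex-2-enal
Product: 3 (1E,3E)-5-methylhexa-1,3-dien-1-yl acetate
Conditions: Ac2O, Et3N, DMAP (cat.), 80 °C; distillation
Reagents that add atoms: acetic anhydride, CC(=O)OC(C)=O
Why: Enol acetylation by amine-mediated γ-deprotonation and O-acetylation of the extended dienolate should form the new C3=C4 bond trans for steric reasons and mainly the 1E enol ester, the only isomer that can reach the s-cis conformation needed in step 3.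

Step 3
Reactants: 3 (1E,3E)-5-methylhexa-1,3-dien-1-yl acetate; 4 ethyl (2E)-4-oxobut-2-enoate
Product: 7 ethyl (1R,2S,5R,6S)-5-acetoxy-6-formyl-2-(propan-2-yl)cyclohex-3-ene-1-carboxylate, via dienophile iminium chloride 5 (not isolated), via cycloadduct iminium chloride 6 (not isolated)
Conditions: (5R)-5-benzyl-2,2,3-trimethylimidazolidin-4-one·HCl (20 mol %), MeCN/H2O (95:5), −10 °C
Reagents that add atoms: none
Why: The secondary amine salt condenses with aldehyde 4 to the E-iminium ion 5, whose lowered LUMO has its larger coefficient on the ester-bearing β-carbon, and a concerted but asynchronous endo [4+2] cycloaddition with s-cis diene 3 gives iminium 6, which water hydrolyses to 7 with release of the catalyst; the closest known reaction type is the iminium-catalysed enantioselective Diels–Alder reaction of enals with 1-acyloxy dienes. Ring A closes by intermolecular [4+2] cycloaddition, suprafacial on both partners, forming the bond from the acetoxy carbon to the iminium α-carbon and the bond from the isopropyl carbon to the β-carbon. The E,E diene places isopropyl and acetoxy cis, the E dienophile places formyl and ester trans, and the endo transition state under the iminium group places formyl cis to both acetoxy and isopropyl. The absolute configuration comes from the catalyst: in the E-iminium ion the benzyl group of the (5R)-imidazolidinone covers the Si face of the α-carbon, so the diene should add to the Re face and make the formyl-bearing carbon S. The step needs regioselectivity, which the acetoxy donor should secure by making the remote isopropyl-bearing terminus the more nucleophilic one, and it needs the catalysed path to outrun the thermal one, which the low temperature and the LUMO lowering should provide.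

Step 4
Reactants: 7 ethyl (1R,2S,5R,6S)-5-acetoxy-6-formyl-2-(propan-2-yl)cyclohex-3-ene-1-carboxylate
Product: 8 ethyl (1R,2S,5R,6S)-5-acetoxy-6-(dimethoxymethyl)-2-(propan-2-yl)cyclohex-3-ene-1-carboxylate
Conditions: HC(OMe)3, PPTS (cat.), MeOH, rt
Reagents that add atoms: trimethyl orthoformate, COC(OC)OC
Why: Acid-catalysed acetalisation with the orthoformate as water scavenger masks the aldehyde at its own oxidation level for the hydride, oxidation and ylide steps, and the mild pyridinium acid should leave the allylic acetate and the α-centre (already in the more stable trans relation to the ester) unchanged.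

Step 5
Reactants: 8 ethyl (1R,2S,5R,6S)-5-acetoxy-6-(dimethoxymethyl)-2-(propan-2-yl)cyclohex-3-ene-1-carboxylate
Product: 9 ethyl (1R,2S,3R,6R)-3-acetoxy-2-(dimethoxymethyl)-6-(propan-2-yl)cyclohexane-1-carboxylate
Conditions: H2 (1 atm), 5% Rh/Al2O3, EtOAc, rt
Reagents that add atoms: none
Why: Heterogeneous catalytic hydrogenation of the cis-disubstituted ring alkene creates no stereocentre, and rhodium on alumina is chosen because it saturates alkenes with little hydrogenolysis of an allylic C–O bond.

Step 6
Reactants: 9 ethyl (1R,2S,3R,6R)-3-acetoxy-2-(dimethoxymethyl)-6-(propan-2-yl)cyclohexane-1-carboxylate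
Product: 10 (1R,2S,3R,4R)-2-(dimethoxymethyl)-3-(hydroxymethyl)-4-(propan-2-yl)cyclohexan-1-ol
Conditions: LiAlH4, THF, 0 °C → rt
Reagents that add atoms: none
Why: Hydride reduction with LiAlH4 should convert the ethyl ester into the primary alcohol and cleave the acetate to the secondary alcohol in one operation while the acetal is inert.

Step 7
Reactants: 10 (1R,2S,3R,4R)-2-(dimethoxymethyl)-3-(hydroxymethyl)-4-(propan-2-yl)cyclohexan-1-ol
Product: 11 (1R,2R,6R)-2-(dimethoxymethyl)-3-oxo-6-(propan-2-yl)cyclohexane-1-carbaldehyde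
Conditions: Dess–Martin periodinane, pyridine, CH2Cl2, 0 °C → rt
Reagents that add atoms: none
Why: Dess–Martin oxidation of both hydroxyl groups should give the keto aldehyde under non-basic conditions, so the two α-centres (both already equatorial) are not at risk and the acetal β to the new ketone is not eliminated.

Step 8
Reactants: 11 (1R,2R,6R)-2-(dimethoxymethyl)-3-oxo-6-(propan-2-yl)cyclohexane-1-carbaldehyde
Product: 12 (2R,3R,4R)-2-(dimethoxymethyl)-3-ethenyl-4-(propan-2-yl)cyclohexan-1-one
Conditions: Ph3PCH3Br, KN(SiMe3)2, THF, 0 °C; then 11, −78 → −20 °C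
Reagents that add atoms: methyltriphenylphosphonium bromide, C[P+](c1ccccc1)(c1ccccc1)c1ccccc1.[Br-]
Why: Wittig methylenation should be chemoselective for the aldehyde over the α-branched ketone at low temperature because unstabilised ylides add to aldehydes far faster, and it delivers the vinyl group used for the later ring closure.

Step 9
Reactants: 12 (2R,3R,4R)-2-(dimethoxymethyl)-3-ethenyl-4-(propan-2-yl)cyclohexan-1-one
Product: 13 (3S,4S,5R,6R)-4-(dimethoxymethyl)-5-ethenyl-6-(propan-2-yl)-1-oxaspiro[2.5]octane
Conditions: Me3SI, KN(SiMe3)2, THF, −10 °C; then 12, −10 → 0 °C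
Reagents that add atoms: trimethylsulfonium iodide, C[S+](C)C.[I-]
Why: Corey–Chaykovsky epoxidation with the unstabilised sulfonium ylide is kinetically controlled and should add along the axial direction of the chair in which all three ring substituents are equatorial, so the new C–C bond ends axial and cis to the acetal group and the oxygen equatorial, which is the configuration of the tertiary carbinol of the target.

Step 10
Reactants: 1 3-methylbutanal (isovaleraldehyde); 14 but-3-en-2-one (methyl vinyl ketone)
Product: 16 (2R)-5-oxo-2-(propan-2-yl)hexanal, via enamine 15 (not isolated)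
Conditions: (R)-2-(methoxydiphenylmethyl)pyrrolidine (5 mol %), ethyl 3,4-dihydroxybenzoate (20 mol %), neat, 4 °C
Reagents that add atoms: none
Why: Enamine-catalysed Michael addition proceeds through the E-enamine 15, whose methoxydiphenylmethyl group blocks one face so that the enone should add to the other and set the isopropyl-bearing centre as R.

Step 11
Reactants: 16 (2R)-5-oxo-2-(propan-2-yl)hexanal
Product: 18 (4R)-4-(propan-2-yl)cyclohex-2-en-1-one, via β-hydroxy ketone 17 (not isolated)
Conditions: LiOH (cat.), i-PrOH, rt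
Reagents that add atoms: none
Why: Intramolecular aldol condensation (methyl ketone enolate onto the aldehyde, then E1cB dehydration of 17) should close ring C as the cyclohexenone faster than the aldehyde α-centre enolises under this mild base.

Step 12
Reactants: 18 (4R)-4-(propan-2-yl)cyclohex-2-en-1-one
Product: 20 (3R,4R)-3-ethenyl-4-(propan-2-yl)cyclohex-1-en-1-yl trifluoromethanesulfonate, via bromomagnesium enolate 19 (not isolated)
Conditions: CH2=CHMgBr, CuI·2LiCl (10 mol %), THF, −78 °C; then N-(5-chloropyridin-2-yl)-N-(trifluoromethanesulfonyl)trifluoromethanesulfonamide, −78 °C → rt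
Reagents that add atoms: vinylmagnesium bromide, C=C[Mg]Br; N-(5-chloropyridin-2-yl)-N-(trifluoromethanesulfonyl)trifluoromethanesulfonamide, O=S(=O)(N(c1ccc(Cl)cn1)S(=O)(=O)C(F)(F)F)C(F)(F)F
Why: Copper-catalysed conjugate addition of the vinyl Grignard reagent should occur anti to the neighbouring isopropyl group to give the trans 3,4 relation, and the regiodefined enolate 19 is trapped on oxygen as the enol triflate (conjugate addition/enolate triflation).

Step 13
Reactants: 20 (3R,4R)-3-ethenyl-4-(propan-2-yl)cyclohex-1-en-1-yl trifluoromethanesulfonate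
Product: 22 (3R,4R)-3-formyl-4-(propan-2-yl)cyclohex-1-en-1-yl trifluoromethanesulfonate, via secondary ozonide 21 (not isolated)
Conditions: O3, CH2Cl2, −78 °C (Sudan red endpoint); then PPh3, −78 °C → rt
Reagents that add atoms: ozone, [O-][O+]=O
Why: Ozonolysis with reductive work-up should cleave the electron-richer vinyl group selectively because the enol triflate alkene is strongly deactivated, and the aldehyde centre stays in the favoured trans arrangement.

Step 14
Reactants: 22 (3R,4R)-3-formyl-4-(propan-2-yl)cyclohex-1-en-1-yl trifluoromethanesulfonate; 23 ethyl 2-(diethoxyphosphoryl)prop-2-enoate; 24 (4-methoxyphenyl)methanol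
Product: 26 ethyl (2E)-2-{[(4-methoxyphenyl)methoxy]methyl}-3-[(1S,6R)-6-(propan-2-yl)-3-(trifluoromethanesulfonyloxy)cyclohex-2-en-1-yl]prop-2-enoate, via sodium phosphonate carbanion 25 (not isolated)
Conditions: 24, NaH, THF, 0 °C; then 23, −20 °C; then 22, −20 °C → rt
Reagents that add atoms: none
Why: Tandem oxa-Michael addition/Horner–Wadsworth–Emmons olefination: the alkoxide of 24 adds to vinylphosphonate 23 to give the stabilised carbanion 25, which should condense with the α-branched aldehyde to the trisubstituted enoate with the ester trans to the ring (E), as is usual for stabilised phosphonate anions.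

Step 15
Reactants: 26 ethyl (2E)-2-{[(4-methoxyphenyl)methoxy]methyl}-3-[(1S,6R)-6-(propan-2-yl)-3-(trifluoromethanesulfonyloxy)cyclohex-2-en-1-yl]prop-2-enoate
Product: 27 ethyl (2E)-3-[(1R,6R)-3-(hydroxymethyl)-6-(propan-2-yl)cyclohex-2-en-1-yl]-2-{[(4-methoxyphenyl)methoxy]methyl}prop-2-enoate
Conditions: Bu3SnCH2OH, Pd(PPh3)4 (5 mol %), LiCl, 1,4-dioxane, 90 °C
Reagents that add atoms: (tributylstannyl)methanol, OC[Sn](CCCC)(CCCC)CCCC
Why: Stille cross-coupling of the enol triflate with the hydroxymethylstannane (oxidative addition to zerovalent palladium, chloride-assisted transmetallation) should install the allylic hydroxymethyl group without moving the ring alkene.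

Step 16
Reactants: 27 ethyl (2E)-3-[(1R,6R)-3-(hydroxymethyl)-6-(propan-2-yl)cyclohex-2-en-1-yl]-2-{[(4-methoxyphenyl)methoxy]methyl}prop-2-enoate
Product: 28 (2E)-3-[(1R,6R)-3-(hydroxymethyl)-6-(propan-2-yl)cyclohex-2-en-1-yl]-2-{[(4-methoxyphenyl)methoxy]methyl}prop-2-enoic acid
Conditions: LiOH, THF/MeOH/H2O, 40 °C; then 1 M HCl to pH 3
Reagents that add atoms: lithium hydroxide, [Li+].[OH-]
Why: Saponification of the hindered conjugated ethyl ester should free the carboxylic acid while the benzyl-type ether and the allylic alcohol are stable to base.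

Step 17
Reactants: 13 (3S,4S,5R,6R)-4-(dimethoxymethyl)-5-ethenyl-6-(propan-2-yl)-1-oxaspiro[2.5]octane; 28 (2E)-3-[(1R,6R)-3-(hydroxymethyl)-6-(propan-2-yl)cyclohex-2-en-1-yl]-2-{[(4-methoxyphenyl)methoxy]methyl}prop-2-enoic acid
Product: 29 [(1S,2S,3R,4R)-2-(dimethoxymethyl)-3-ethenyl-1-hydroxy-4-(propan-2-yl)cyclohexyl]methyl ester of acid 28
Conditions: Cs2CO3 (0.3 equiv), DMF, 80 °C
Reagents that add atoms: none
Why: SN2 opening of the 2,2-disubstituted epoxide by the caesium carboxylate should occur at the unsubstituted CH2 carbon, so the C–O bond at the quaternary carbon is not touched and its configuration is kept, and the free primary alcohol of 28 is far less nucleophilic than its carboxylate.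

Step 18
Reactants: 29 [(1S,2S,3R,4R)-2-(dimethoxymethyl)-3-ethenyl-1-hydroxy-4-(propan-2-yl)cyclohexyl]methyl ester of acid 28
Product: 30 [(1S,2S,3R,4R)-3-ethenyl-2-formyl-1-hydroxy-4-(propan-2-yl)cyclohexyl]methyl ester of acid 28
Conditions: PPTS (cat.), acetone/H2O (9:1), 50 °C
Reagents that add atoms: water, O
Why: Mild acid-catalysed acetal hydrolysis should unmask the aldehyde without affecting the 4-methoxybenzyl ether, the ester or the tertiary alcohol.

Step 19
Reactants: 30 [(1S,2S,3R,4R)-3-ethenyl-2-formyl-1-hydroxy-4-(propan-2-yl)cyclohexyl]methyl ester of acid 28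
Product: 31 [(1S,2S,3R,4R)-2-carboxy-3-ethenyl-1-hydroxy-4-(propan-2-yl)cyclohexyl]methyl ester of acid 28
Conditions: NaClO2, NaH2PO4, 2-methylbut-2-ene, t-BuOH/H2O, 0 °C → rt
Reagents that add atoms: sodium chlorite, [Na+].[O-]Cl=O
Why: Pinnick oxidation should convert the aldehyde into the carboxylic acid chemoselectively in the presence of the free primary allylic and tertiary alcohols and of the alkenes, the hypochlorous acid formed being removed by the alkene scavenger.

Step 20
Reactants: 31 [(1S,2S,3R,4R)-2-carboxy-3-ethenyl-1-hydroxy-4-(propan-2-yl)cyclohexyl]methyl ester of acid 28; 32 tert-butyl 2-(bromomethyl)prop-2-enoate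
Product: 33 2-(tert-butoxycarbonyl)prop-2-en-1-yl ester of acid 31
Conditions: KHCO3, DMF, rt
Reagents that add atoms: none
Why: Carboxylate O-alkylation with the allylic bromide (SN2 and SN2′ lead to the same 2-substituted allyl ester) should form the ester bond of the future lactone under conditions too weakly basic to alkylate the hydroxyl groups.

Step 21
Reactants: 33 2-(tert-butoxycarbonyl)prop-2-en-1-yl ester of acid 31
Product: 34 ring B lactone carrying the tert-butyl ester and the 4-methoxybenzyl ether of the target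
Conditions: second-generation Grubbs catalyst RuCl2(=CHPh)(PCy3)(H2IMes) (10 mol %), toluene (0.005 M), 80 °C
Reagents that add atoms: none
Why: Ring-closing olefin metathesis between the vinyl group and the 1,1-disubstituted acrylate should close the seven-membered ring B, the ring forcing the ring carbon and the OCH2 group cis about the new trisubstituted alkene, while the trisubstituted alkenes of the ring C part are too hindered to take part.

Step 22
Reactants: 34 ring B lactone carrying the tert-butyl ester and the 4-methoxybenzyl ether of the target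
Product: 35 CNP0361406.2 (target)
Conditions: CF3CO2H/CH2Cl2 (1:4), anisole, 0 °C; aqueous NaHCO3 work-up
Reagents that add atoms: none
Why: Acidolysis should cleave the tert-butyl ester (loss of the tert-butyl cation as the alkene) and the 4-methoxybenzyl ether (cation trapped by anisole) together, while the lactone, the acrylate ester and the tertiary alcohol cannot form a stabilised cation and should survive.

**Compound list**

1 | 3-methylbutanal (isovaleraldehyde) | CC(C)CC=O | starting material
2 | (2E)-5-methylhex-2-enal | CC(C)C/C=C/C=O | intermediate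
3 | (1E,3E)-5-methylhexa-1,3-dien-1-yl acetate | CC(C)/C=C/C=C/OC(C)=O | intermediate
4 | ethyl (2E)-4-oxobut-2-enoate | CCOC(=O)/C=C/C=O | starting material
5 | E-iminium chloride of 4 with (5R)-5-benzyl-2,2,3-trimethylimidazolidin-4-one | CCOC(=O)/C=C/C=[N+]1\[C@H](Cc2ccccc2)C(=O)N(C)C1(C)C.[Cl-] | intermediate
6 | iminium chloride of cycloadduct 7 with the same imidazolidinone | CC(C)[C@H]1C=C[C@@H](OC(C)=O)[C@@H](C=[N+]2[C@H](Cc3ccccc3)C(=O)N(C)C2(C)C)[C@@H]1C(=O)OCC.[Cl-] | intermediate
7 | ethyl (1R,2S,5R,6S)-5-acetoxy-6-formyl-2-(propan-2-yl)cyclohex-3-ene-1-carboxylate | CC(C)[C@H]1C=C[C@@H](OC(C)=O)[C@@H](C=O)[C@@H]1C(=O)OCC | intermediate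
8 | ethyl (1R,2S,5R,6S)-5-acetoxy-6-(dimethoxymethyl)-2-(propan-2-yl)cyclohex-3-ene-1-carboxylate | CC(C)[C@H]1C=C[C@@H](OC(C)=O)[C@@H](C(OC)OC)[C@@H]1C(=O)OCC | intermediate
9 | ethyl (1R,2S,3R,6R)-3-acetoxy-2-(dimethoxymethyl)-6-(propan-2-yl)cyclohexane-1-carboxylate | CC(C)[C@H]1CC[C@@H](OC(C)=O)[C@@H](C(OC)OC)[C@@H]1C(=O)OCC | intermediate
10 | (1R,2S,3R,4R)-2-(dimethoxymethyl)-3-(hydroxymethyl)-4-(propan-2-yl)cyclohexan-1-ol | CC(C)[C@H]1CC[C@@H](O)[C@@H](C(OC)OC)[C@@H]1CO | intermediate
11 | (1R,2R,6R)-2-(dimethoxymethyl)-3-oxo-6-(propan-2-yl)cyclohexane-1-carbaldehyde | CC(C)[C@H]1CCC(=O)[C@@H](C(OC)OC)[C@@H]1C=O | intermediate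
12 | (2R,3R,4R)-2-(dimethoxymethyl)-3-ethenyl-4-(propan-2-yl)cyclohexan-1-one | CC(C)[C@H]1CCC(=O)[C@@H](C(OC)OC)[C@@H]1C=C | intermediate
13 | (3S,4S,5R,6R)-4-(dimethoxymethyl)-5-ethenyl-6-(propan-2-yl)-1-oxaspiro[2.5]octane (epoxide CH2 axial, cis to the acetal group) | CC(C)[C@H]1CC[C@@]2(CO2)[C@@H](C(OC)OC)[C@@H]1C=C | intermediate
14 | but-3-en-2-one (methyl vinyl ketone) | CC(=O)C=C | starting material
15 | E-enamine of 1 with (R)-2-(methoxydiphenylmethyl)pyrrolidine | CC(C)/C=C/N1CCC[C@@H]1C(OC)(c1ccccc1)c1ccccc1 | intermediate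
16 | (2R)-5-oxo-2-(propan-2-yl)hexanal | O=C[C@@H](C(C)C)CCC(C)=O | intermediate
17 | (4R)-3-hydroxy-4-(propan-2-yl)cyclohexan-1-one (carbinol centre undefined) | CC(C)[C@H]1CCC(=O)CC1O | intermediate
18 | (4R)-4-(propan-2-yl)cyclohex-2-en-1-one ((R)-cryptone) | CC(C)[C@H]1CCC(=O)C=C1 | intermediate
19 | bromomagnesium (3R,4R)-3-ethenyl-4-(propan-2-yl)cyclohex-1-en-1-olate | C=C[C@H]1C=C(O[Mg]Br)CC[C@@H]1C(C)C | intermediate
20 | (3R,4R)-3-ethenyl-4-(propan-2-yl)cyclohex-1-en-1-yl trifluoromethanesulfonate (trans) | C=C[C@H]1C=C(OS(=O)(=O)C(F)(F)F)CC[C@@H]1C(C)C | intermediate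
21 | secondary ozonide (1,2,4-trioxolan-3-yl in place of the vinyl group of 20) | C1OC(OO1)[C@H]1C=C(OS(=O)(=O)C(F)(F)F)CC[C@@H]1C(C)C | intermediate
22 | (3R,4R)-3-formyl-4-(propan-2-yl)cyclohex-1-en-1-yl trifluoromethanesulfonate | O=C[C@H]1C=C(OS(=O)(=O)C(F)(F)F)CC[C@@H]1C(C)C | intermediate
23 | ethyl 2-(diethoxyphosphoryl)prop-2-enoate | CCOC(=O)C(=C)P(=O)(OCC)OCC | starting material
24 | (4-methoxyphenyl)methanol | COc1ccc(CO)cc1 | starting material
25 | sodium salt of the carbanion of ethyl 2-(diethoxyphosphoryl)-3-[(4-methoxyphenyl)methoxy]propanoate | CCOC(=O)[C-](COCc1ccc(OC)cc1)P(=O)(OCC)OCC.[Na+] | intermediate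
26 | ethyl (2E)-2-{[(4-methoxyphenyl)methoxy]methyl}-3-[(1S,6R)-6-(propan-2-yl)-3-(trifluoromethanesulfonyloxy)cyclohex-2-en-1-yl]prop-2-enoate | CCOC(=O)/C(=C/[C@H]1C=C(OS(=O)(=O)C(F)(F)F)CC[C@@H]1C(C)C)COCc1ccc(OC)cc1 | intermediate
27 | ethyl (2E)-3-[(1R,6R)-3-(hydroxymethyl)-6-(propan-2-yl)cyclohex-2-en-1-yl]-2-{[(4-methoxyphenyl)methoxy]methyl}prop-2-enoate | CCOC(=O)/C(=C/[C@H]1C=C(CO)CC[C@@H]1C(C)C)COCc1ccc(OC)cc1 | intermediate
28 | (2E)-3-[(1R,6R)-3-(hydroxymethyl)-6-(propan-2-yl)cyclohex-2-en-1-yl]-2-{[(4-methoxyphenyl)methoxy]methyl}prop-2-enoic acid (ring C acid) | OC(=O)/C(=C/[C@H]1C=C(CO)CC[C@@H]1C(C)C)COCc1ccc(OC)cc1 | intermediate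
29 | [(1S,2S,3R,4R)-2-(dimethoxymethyl)-3-ethenyl-1-hydroxy-4-(propan-2-yl)cyclohexyl]methyl ester of acid 28 | CC(C)[C@H]1CC[C@@](O)(COC(=O)/C(=C/[C@H]2C=C(CO)CC[C@@H]2C(C)C)COCc2ccc(OC)cc2)[C@@H](C(OC)OC)[C@@H]1C=C | intermediate
30 | [(1S,2S,3R,4R)-3-ethenyl-2-formyl-1-hydroxy-4-(propan-2-yl)cyclohexyl]methyl ester of acid 28 | CC(C)[C@H]1CC[C@@](O)(COC(=O)/C(=C/[C@H]2C=C(CO)CC[C@@H]2C(C)C)COCc2ccc(OC)cc2)[C@@H](C=O)[C@@H]1C=C | intermediate
31 | [(1S,2S,3R,4R)-2-carboxy-3-ethenyl-1-hydroxy-4-(propan-2-yl)cyclohexyl]methyl ester of acid 28 | CC(C)[C@H]1CC[C@@](O)(COC(=O)/C(=C/[C@H]2C=C(CO)CC[C@@H]2C(C)C)COCc2ccc(OC)cc2)[C@@H](C(=O)O)[C@@H]1C=C | intermediate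
32 | tert-butyl 2-(bromomethyl)prop-2-enoate | C=C(CBr)C(=O)OC(C)(C)C | starting material
33 | 2-(tert-butoxycarbonyl)prop-2-en-1-yl ester of the ring carboxylic acid of 31 | CC(C)[C@H]1CC[C@@](O)(COC(=O)/C(=C/[C@H]2C=C(CO)CC[C@@H]2C(C)C)COCc2ccc(OC)cc2)[C@@H](C(=O)OCC(=C)C(=O)OC(C)(C)C)[C@@H]1C=C | intermediate
34 | tert-butyl ester and side-chain 4-methoxybenzyl ether of the target (seven-membered unsaturated lactone trans-fused to ring A) | CC(C)[C@H]1CC[C@@](O)(COC(=O)/C(=C/[C@H]2C=C(CO)CC[C@@H]2C(C)C)COCc2ccc(OC)cc2)[C@H]2C(=O)OCC(C(=O)OC(C)(C)C)=C[C@H]12 | intermediate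
35 | CNP0361406.2: ring A cyclohexane trans-fused to the unsaturated seven-membered lactone acid (ring B), tertiary alcohol, CH2 ester of the (E)-2-(hydroxymethyl)acrylic acid carrying ring C | CC(C)[C@H]1CC[C@@](O)(COC(=O)/C(=C/[C@H]2C=C(CO)CC[C@@H]2C(C)C)CO)[C@H]2C(=O)OCC(C(=O)O)=C[C@H]12 | target

**Step count and risks**

Total: 22 steps. Longest linear sequence: 15 steps (steps 1–9 and 17–22, from 1 to 35); the ring C branch (steps 10–16) has 7 steps.

Steps most likely to fail:

Step 3. The cycloaddition may run without catalyst control, because the aldehyde ester is electrophilic enough to react thermally, which would erode the enantiomeric purity. The diene may also add in the wrong orientation, because acetoxy is only a weak donor against the alkyl group at the other terminus. The fallback sets out from 3 and returns at 7. Diene 3 is combined with the auxiliary-bound dienophile ethyl (2E)-4-[(4R)-4-benzyl-2-oxo-1,3-oxazolidin-3-yl]-4-oxobut-2-enoate F1 (from monoethyl fumarate through its acid chloride and the lithiated oxazolidinone) under Et2AlCl in CH2Cl2 at −78 °C. The chelated s-cis acyl imide should be attacked endo on the face away from the benzyl group, the same face as in step 3, and the strongly polarised chelate should sharpen the regiocontrol, giving the imide cycloadduct F2. LiBH4 (THF, MeOH, 0 °C) removes the auxiliary reductively to the primary alcohol ethyl (1R,2S,5R,6R)-5-acetoxy-6-(hydroxymethyl)-2-(propan-2-yl)cyclohex-3-ene-1-carboxylate F3, and Dess–Martin oxidation of F3 gives 7.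

Step 14. Control over the alkene geometry may be lost, and aldehyde 22 may be epimerised or its ring alkene shifted, because alkoxide and carbanion are both present; the oxa-Michael step may also revert. The fallback sets out from 22 and returns at 26. The lithium enolate (LDA, THF, −78 °C) of ethyl 3-[(4-methoxyphenyl)methoxy]propanoate F4 (from 24 and ethyl acrylate by base-catalysed conjugate addition) adds to 22 to give the β-hydroxy ester F5 as a diastereomer mixture. Mesylation (MsCl, Et3N, 0 °C) gives the mesylate F6, and E1cB elimination with DBU should give the more stable E enoate 26.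

Step 17. Substitution at the axial, neopentyl-like epoxide CH2 by the weakly nucleophilic conjugated carboxylate may be slow, and prolonged heating may shift the skipped diene of 28 or cost the acetal. The fallback sets out from 13 (with 27 as source of the acid partner) and returns at 29. Hydroxide (KOH, DMSO/H2O, 90 °C) opens 13 at the CH2 carbon to the diol (1S,2S,3R,4R)-2-(dimethoxymethyl)-3-ethenyl-1-(hydroxymethyl)-4-(propan-2-yl)cyclohexan-1-ol F7, the quaternary centre being untouched. Alcohol 27 is silylated (TBSCl, imidazole) to the tert-butyldimethylsilyl ether F8 and saponified (LiOH) to the silyl ether acid F9. Yamaguchi esterification (2,4,6-trichlorobenzoyl chloride, Et3N, then F7 and DMAP) should acylate only the primary hydroxyl of F7 and give the silyl ether of 29 F10, from which HF·pyridine in THF removes the silyl group to give 29.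

**Further compounds**

F1 | step 3 | ethyl (2E)-4-[(4R)-4-benzyl-2-oxo-1,3-oxazolidin-3-yl]-4-oxobut-2-enoate | CCOC(=O)/C=C/C(=O)N1[C@H](Cc2ccccc2)COC1=O
F2 | step 3 | imide cycloadduct (the formyl group of 7 replaced by the N-acyl oxazolidinone) | CC(C)[C@H]1C=C[C@@H](OC(C)=O)[C@@H](C(=O)N2[C@H](Cc3ccccc3)COC2=O)[C@@H]1C(=O)OCC
F3 | step 3 | ethyl (1R,2S,5R,6R)-5-acetoxy-6-(hydroxymethyl)-2-(propan-2-yl)cyclohex-3-ene-1-carboxylate | CC(C)[C@H]1C=C[C@@H](OC(C)=O)[C@@H](CO)[C@@H]1C(=O)OCC
F4 | step 14 | ethyl 3-[(4-methoxyphenyl)methoxy]propanoate | CCOC(=O)CCOCc1ccc(OC)cc1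
F5 | step 14 | β-hydroxy ester from the aldol addition of F4 to 22 | CCOC(=O)C(COCc1ccc(OC)cc1)C(O)[C@H]1C=C(OS(=O)(=O)C(F)(F)F)CC[C@@H]1C(C)C
F6 | step 14 | mesylate of F5 | CCOC(=O)C(COCc1ccc(OC)cc1)C(OS(C)(=O)=O)[C@H]1C=C(OS(=O)(=O)C(F)(F)F)CC[C@@H]1C(C)C
F7 | step 17 | (1S,2S,3R,4R)-2-(dimethoxymethyl)-3-ethenyl-1-(hydroxymethyl)-4-(propan-2-yl)cyclohexan-1-ol | CC(C)[C@H]1CC[C@@](O)(CO)[C@@H](C(OC)OC)[C@@H]1C=C
F8 | step 17 | tert-butyldimethylsilyl ether of 27 | CCOC(=O)/C(=C/[C@H]1C=C(CO[Si](C)(C)C(C)(C)C)CC[C@@H]1C(C)C)COCc1ccc(OC)cc1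
F9 | step 17 | tert-butyldimethylsilyl ether of 28 | OC(=O)/C(=C/[C@H]1C=C(CO[Si](C)(C)C(C)(C)C)CC[C@@H]1C(C)C)COCc1ccc(OC)cc1
F10 | step 17 | tert-butyldimethylsilyl ether of 29 | CC(C)[C@H]1CC[C@@](O)(COC(=O)/C(=C/[C@H]2C=C(CO[Si](C)(C)C(C)(C)C)CC[C@@H]2C(C)C)COCc2ccc(OC)cc2)[C@@H](C(OC)OC)[C@@H]1C=C
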